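The furan ring is disconnected at O1–C2. Read backwards, the array O1, C2 (bearing ring B), C3 and the formyl carbon is that of an isoaurone (3-benzylidenebenzofuran-2-one) at the lactol level, with the ring oxygen moved from the formyl carbon to the benzylidene carbon. The key step oxidises the open lactol, a 2-(2-hydroxyaryl)-3-arylacrolein, so that the ring A phenol oxygen bonds to the benzylidene carbon and the aromatic 3-formylbenzofuran forms in one operation. In this precursor ring A carries two methyl ethers and the complete hydroxyalkyl chain, ring B two benzyl ethers. Knoevenagel condensation and lactone reduction assemble it; demethylation and hydrogenolysis finish.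

Key step: step 8

Remark on the chemistry: the target has no stereocentre and no other stereogenic element, so no enantioselective step is needed; the only stereo-elements on the way are alkene geometries and transient racemic centres that are destroyed again.

Design remark: the tertiary alcohol is carried unprotected from step 3 onwards. For that reason no step uses a mineral acid or a boron or aluminium halide, which could ionise it or, once the neighbouring phenol is free, close a dimethylchroman.

Step 1
Reactants: 1 4-hydroxy-2,6-dimethoxybenzaldehyde; 2 methyl (triphenyl-λ5-phosphanylidene)acetate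
Product: 3 methyl (2E)-3-(4-hydroxy-2,6-dimethoxyphenyl)prop-2-enoate
Conditions: PhMe, 110 °C
Reagents that add atoms: none
Why: Wittig olefination with a stabilised ylide tolerates the free phenol and should give the E-cinnamate, whose geometry is removed in step 2.

Step 2
Reactants: 3 methyl (2E)-3-(4-hydroxy-2,6-dimethoxyphenyl)prop-2-enoate
Product: 4 methyl 3-(4-hydroxy-2,6-dimethoxyphenyl)propanoate
Conditions: H2 (1 atm), 10% Pd/C, EtOAc, rt
Reagents that add atoms: none
Why: Catalytic hydrogenation of a conjugated alkene; nothing else in 3 is reducible under these conditions.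

Step 3
Reactants: 4 methyl 3-(4-hydroxy-2,6-dimethoxyphenyl)propanoate
Product: 5 4-(3-hydroxy-3-methylbutyl)-3,5-dimethoxyphenol
Conditions: MeMgBr (4 equiv), THF, 0 °C → rt; aq NH4Cl
Reagents that add atoms: methylmagnesium bromide, C[Mg]Br
Why: Double Grignard addition to the ester, after the first equivalent has deprotonated the phenol, should give the tertiary alcohol and with it the symmetric phenol.

Step 4
Reactants: 5 4-(3-hydroxy-3-methylbutyl)-3,5-dimethoxyphenol; 6 glyoxylic acid
Product: 7 2-hydroxy-2-[6-hydroxy-3-(3-hydroxy-3-methylbutyl)-2,4-dimethoxyphenyl]acetic acid (racemic)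
Conditions: NaOH (2.5 equiv), H2O, 0 °C → rt; then aq HCl to pH 3, 0 °C
Reagents that add atoms: none
Why: Ortho-hydroxyalkylation of a phenolate by glyoxylate (aldol-type aromatic substitution) can only occur at the two ortho positions, which are equivalent by symmetry because the para position is blocked; the new stereocentre is racemic and is removed in step 5.

Step 5
Reactants: 7 2-hydroxy-2-[6-hydroxy-3-(3-hydroxy-3-methylbutyl)-2,4-dimethoxyphenyl]acetic acid
Product: 9 5-(3-hydroxy-3-methylbutyl)-4,6-dimethoxy-1-benzofuran-2(3H)-one, via hydroxyphenylacetic acid 8 (not isolated)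
Conditions: H2 (1 atm), 10% Pd/C, AcOH, 40 °C; filter; then PhMe, reflux (Dean–Stark)
Reagents that add atoms: none
Why: Hydrogenolysis of the benzylic hydroxyl, which the ortho-hydroxy and ortho,para-dimethoxy substituents make labile enough to do without mineral acid, followed by thermal lactonisation of the 2-hydroxyphenylacetic acid onto its only ortho hydroxyl.

Step 6
Reactants: 9 5-(3-hydroxy-3-methylbutyl)-4,6-dimethoxy-1-benzofuran-2(3H)-one; 10 2,4-bis(benzyloxy)benzaldehyde
Product: 11 (3Z)-3-[2,4-bis(benzyloxy)benzylidene]-5-(3-hydroxy-3-methylbutyl)-4,6-dimethoxy-1-benzofuran-2(3H)-one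
Conditions: piperidine (0.1 equiv), AcOH (0.1 equiv), 4 Å MS, PhMe, 80 °C
Reagents that add atoms: none
Why: Knoevenagel condensation at the acidic C3 methylene of a benzofuran-2(3H)-one under catalytic amine–acid conditions (catalytic so that the aryl lactone is not aminolysed); the 4-methoxy group should push the aryl group to the carbonyl side (Z), but either geometry serves.

Step 7
Reactants: 11 (3Z)-3-[2,4-bis(benzyloxy)benzylidene]-5-(3-hydroxy-3-methylbutyl)-4,6-dimethoxy-1-benzofuran-2(3H)-one
Product: 13 (2Z)-3-[2,4-bis(benzyloxy)phenyl]-2-[6-hydroxy-3-(3-hydroxy-3-methylbutyl)-2,4-dimethoxyphenyl]prop-2-enal, via lactol 12 (not isolated)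
Conditions: DIBAL-H (2.2 equiv), CH2Cl2, −78 °C; MeOH, then aq Rochelle salt
Reagents that add atoms: none
Why: Partial reduction of a lactone to the lactol by DIBAL at low temperature, where the tetrahedral aluminate survives until work-up; lactol 12 is the ring tautomer of hydroxy-enal 13, and the equilibrium mixture is carried on and drawn in its open form.

Step 8
Reactants: 13 (2Z)-3-[2,4-bis(benzyloxy)phenyl]-2-[6-hydroxy-3-(3-hydroxy-3-methylbutyl)-2,4-dimethoxyphenyl]prop-2-enal
Product: 15 2-[2,4-bis(benzyloxy)phenyl]-5-(3-hydroxy-3-methylbutyl)-4,6-dimethoxy-1-benzofuran-3-carbaldehyde, via 3-iodo-2,3-dihydrobenzofuran 14 (not isolated)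
Conditions: I2 (1.2 equiv, added slowly), K2CO3 (3 equiv), THF, 0 °C → rt, dark; aq Na2S2O3
Reagents that add atoms: none
Why: Proposed new method: carbonate ionises the phenol of 13 and iodine is taken up at the enal α-carbon, either directly (the 2,4-dibenzyloxyphenyl group on the β-carbon polarises the alkene and carries the positive charge as a para-quinoid oxocarbenium ion) or through the enolate formed when the phenoxide adds reversibly to the β-carbon; both paths place the phenol oxygen on the benzylidene carbon in iodide 14, which should lose HI at once (anti-elimination of the C2–H, or ionisation of the tertiary C–I bond assisted by ring A) to give the aromatic furan. The closest known reaction type is the iodine- or iodine(III)-mediated oxidative cyclisation of 2-hydroxystilbenes to 2-arylbenzofurans; new are the formyl group on the alkene carbon that bears the phenol ring and the lactol/hydroxy-enal tautomerism of the substrate. The furan ring closes by O–C bond formation in a 5-endo sense onto a cationic (iodonium-opened) benzylic carbon, which the restriction on 5-endo-trig attack at neutral alkenes does not cover. No stereocentre is created in the product: the two transient centres of 14 are destroyed on aromatisation, and for the same reason the alkene geometry of 13 is of no consequence. The step needs O-attack at the benzylidene carbon to outrun iodination of ring A and re-oxidation of lactol 12 to lactone 11, and it needs a single direction of closure; the cation-stabilising ring B, irreversible aromatisation set against reversible lactol closure, anhydrous aprotic conditions with little more than one equivalent of iodine, and the fact that the second ortho oxygen of ring A is a methyl ether should secure this.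

Step 9
Reactants: 15 2-[2,4-bis(benzyloxy)phenyl]-5-(3-hydroxy-3-methylbutyl)-4,6-dimethoxy-1-benzofuran-3-carbaldehyde
Product: 16 2-[2,4-bis(benzyloxy)phenyl]-4-hydroxy-5-(3-hydroxy-3-methylbutyl)-6-methoxy-1-benzofuran-3-carbaldehyde
Conditions: MgI2·OEt2 (3 equiv), THF, 50 °C; aq NH4Cl
Reagents that add atoms: none
Why: Chelation-controlled demethylation, in which magnesium bridges the formyl oxygen and the peri 4-methoxy oxygen and iodide removes that methyl group by SN2, should leave the unchelated 6-methoxy group and, because no protic or strongly ionising acid is present, the tertiary alcohol.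

Step 10
Reactants: 16 2-[2,4-bis(benzyloxy)phenyl]-4-hydroxy-5-(3-hydroxy-3-methylbutyl)-6-methoxy-1-benzofuran-3-carbaldehyde
Product: 17 2-(2,4-dihydroxyphenyl)-4-hydroxy-5-(3-hydroxy-3-methylbutyl)-6-methoxy-1-benzofuran-3-carbaldehyde (ebenfuran V)
Conditions: H2 (1 atm), 10% Pd/C, EtOAc, rt
Reagents that add atoms: none
Why: Neutral hydrogenolysis of the two aryl benzyl ethers should spare the hydrogen-bonded, vinylogous-ester-type aldehyde and the tertiary alcohol, and no acid is present that could close a chroman.

Compound list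
1 | 4-hydroxy-2,6-dimethoxybenzaldehyde | COc1cc(O)cc(OC)c1C=O | starting material
2 | methyl (triphenyl-λ5-phosphanylidene)acetate | COC(=O)C=P(c1ccccc1)(c1ccccc1)c1ccccc1 | starting material
3 | methyl (2E)-3-(4-hydroxy-2,6-dimethoxyphenyl)prop-2-enoate | COC(=O)/C=C/c1c(OC)cc(O)cc1OC | intermediate
4 | methyl 3-(4-hydroxy-2,6-dimethoxyphenyl)propanoate | COC(=O)CCc1c(OC)cc(O)cc1OC | intermediate
5 | 4-(3-hydroxy-3-methylbutyl)-3,5-dimethoxyphenol | COc1cc(O)cc(OC)c1CCC(C)(C)O | intermediate
6 | glyoxylic acid | O=CC(=O)O | starting material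
7 | 2-hydroxy-2-[6-hydroxy-3-(3-hydroxy-3-methylbutyl)-2,4-dimethoxyphenyl]acetic acid (racemic) | OC(C(=O)O)c1c(O)cc(OC)c(CCC(C)(C)O)c1OC | intermediate
8 | 2-[6-hydroxy-3-(3-hydroxy-3-methylbutyl)-2,4-dimethoxyphenyl]acetic acid | OC(=O)Cc1c(O)cc(OC)c(CCC(C)(C)O)c1OC | intermediate
9 | 5-(3-hydroxy-3-methylbutyl)-4,6-dimethoxy-1-benzofuran-2(3H)-one | O=C1Cc2c(OC)c(CCC(C)(C)O)c(OC)cc2O1 | intermediate
10 | 2,4-bis(benzyloxy)benzaldehyde | O=Cc1ccc(OCc2ccccc2)cc1OCc1ccccc1 | starting material
11 | (3Z)-3-[2,4-bis(benzyloxy)benzylidene]-5-(3-hydroxy-3-methylbutyl)-4,6-dimethoxy-1-benzofuran-2(3H)-one | O=C1Oc2cc(OC)c(CCC(C)(C)O)c(OC)c2/C1=C/c1ccc(OCc2ccccc2)cc1OCc1ccccc1 | intermediate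
12 | (3Z)-3-[2,4-bis(benzyloxy)benzylidene]-5-(3-hydroxy-3-methylbutyl)-4,6-dimethoxy-2,3-dihydro-1-benzofuran-2-ol (racemic lactol) | OC1Oc2cc(OC)c(CCC(C)(C)O)c(OC)c2/C1=C/c1ccc(OCc2ccccc2)cc1OCc1ccccc1 | intermediate
13 | (2Z)-3-[2,4-bis(benzyloxy)phenyl]-2-[6-hydroxy-3-(3-hydroxy-3-methylbutyl)-2,4-dimethoxyphenyl]prop-2-enal | O=C/C(=C\c1ccc(OCc2ccccc2)cc1OCc1ccccc1)c1c(O)cc(OC)c(CCC(C)(C)O)c1OC | intermediate
14 | 2-[2,4-bis(benzyloxy)phenyl]-5-(3-hydroxy-3-methylbutyl)-3-iodo-4,6-dimethoxy-2,3-dihydro-1-benzofuran-3-carbaldehyde (racemic, either relative configuration) | COc1cc2OC(c3ccc(OCc4ccccc4)cc3OCc3ccccc3)C(I)(C=O)c2c(OC)c1CCC(C)(C)O | intermediate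
15 | 2-[2,4-bis(benzyloxy)phenyl]-5-(3-hydroxy-3-methylbutyl)-4,6-dimethoxy-1-benzofuran-3-carbaldehyde | COc1cc2oc(-c3ccc(OCc4ccccc4)cc3OCc3ccccc3)c(C=O)c2c(OC)c1CCC(C)(C)O | intermediate
16 | 2-[2,4-bis(benzyloxy)phenyl]-4-hydroxy-5-(3-hydroxy-3-methylbutyl)-6-methoxy-1-benzofuran-3-carbaldehyde | COc1cc2oc(-c3ccc(OCc4ccccc4)cc3OCc3ccccc3)c(C=O)c2c(O)c1CCC(C)(C)O | intermediate
17 | 2-(2,4-dihydroxyphenyl)-4-hydroxy-5-(3-hydroxy-3-methylbutyl)-6-methoxy-1-benzofuran-3-carbaldehyde (ebenfuran V) | COc1cc2oc(-c3ccc(O)cc3O)c(C=O)c2c(O)c1CCC(C)(C)O | target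

Total step count: 10
Longest linear sequence: 10 steps (1 → 17); aldehyde 10 enters in step 6 as purchased.

Steps most likely to fail

Step 8 (proposed new method). The oxidative closure may lose to electrophilic iodination of ring A at its one free position, or to re-oxidation of the lactol tautomer to the lactone. Iodination of ring A alone need not be fatal, since aryl–iodine bonds are also cleaved under the hydrogenolysis conditions of step 10. Should the closure itself not be achievable, 15 would be reached by known alkyne chemistry that sets out from phenol 5 and aldehyde 10. Mono-iodination of 5 ortho to the hydroxyl group (NIS, MeCN, 0 °C; one product by symmetry) would give 2-iodo-4-(3-hydroxy-3-methylbutyl)-3,5-dimethoxyphenol F1. Seyferth–Gilbert homologation of 10 with the Ohira–Bestmann reagent (K2CO3, MeOH) would give 2,4-bis(benzyloxy)-1-ethynylbenzene F2. Sonogashira coupling of the two (PdCl2(PPh3)2, CuI, Et3N, THF, rt) would give 2-{[2,4-bis(benzyloxy)phenyl]ethynyl}-4-(3-hydroxy-3-methylbutyl)-3,5-dimethoxyphenol F3. A 5-endo-dig iodocyclisation (I2, NaHCO3, MeCN, rt) would then give 4-{2-[2,4-bis(benzyloxy)phenyl]-3-iodo-4,6-dimethoxy-1-benzofuran-5-yl}-2-methylbutan-2-ol F4. Iodine–magnesium exchange (iPrMgCl·LiCl, THF, −40 °C, one extra equivalent for the alkoxide) and quenching with DMF would rejoin the route at 15.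

Step 9. The seven-membered magnesium chelate between the formyl group and the peri methoxy group may be too weak for clean cleavage, or the Lewis acid may start to ionise the tertiary alcohol. The fallback inverts the end game and replaces Lewis-acid cleavage by nucleophilic dealkylation. It sets out from 15, which would first be hydrogenolysed (H2, Pd/C, EtOAc) to 2-(2,4-dihydroxyphenyl)-5-(3-hydroxy-3-methylbutyl)-4,6-dimethoxy-1-benzofuran-3-carbaldehyde F5. Sodium ethanethiolate in DMF at about 100 °C would then remove one methyl group by SN2. The 4-methoxy group is the one flanked on both sides and its phenoxide is held by the formyl oxygen, so it should be preferred, and the phenoxide formed on ring A should discourage a second cleavage. This arrives directly at target 17.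

Step 7. Hydride may over-reduce past the lactol, because the tetrahedral aluminate of an aryl lactone has a phenoxide as leaving group and can collapse early. The fallback sets out from 11, which would be opened with the aluminium amide of N,O-dimethylhydroxylamine (MeNHOMe·HCl, AlMe3, CH2Cl2, 0 °C → rt) to (2Z)-3-[2,4-bis(benzyloxy)phenyl]-2-[6-hydroxy-3-(3-hydroxy-3-methylbutyl)-2,4-dimethoxyphenyl]-N-methoxy-N-methylprop-2-enamide F6. Reduction of this Weinreb amide (LiAlH4, THF, −40 °C) stops at the chelated tetrahedral stage and should release hydroxy-enal 13 on work-up, where the route is rejoined.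

Further compounds
F1 | step 8 | 2-iodo-4-(3-hydroxy-3-methylbutyl)-3,5-dimethoxyphenol | COc1cc(O)c(I)c(OC)c1CCC(C)(C)O
F2 | step 8 | 2,4-bis(benzyloxy)-1-ethynylbenzene | C#Cc1ccc(OCc2ccccc2)cc1OCc1ccccc1
F3 | step 8 | 2-{[2,4-bis(benzyloxy)phenyl]ethynyl}-4-(3-hydroxy-3-methylbutyl)-3,5-dimethoxyphenol | COc1cc(O)c(C#Cc2ccc(OCc3ccccc3)cc2OCc2ccccc2)c(OC)c1CCC(C)(C)O
F4 | step 8 | 4-{2-[2,4-bis(benzyloxy)phenyl]-3-iodo-4,6-dimethoxy-1-benzofuran-5-yl}-2-methylbutan-2-ol | COc1cc2oc(-c3ccc(OCc4ccccc4)cc3OCc3ccccc3)c(I)c2c(OC)c1CCC(C)(C)O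
F5 | step 9 | 2-(2,4-dihydroxyphenyl)-5-(3-hydroxy-3-methylbutyl)-4,6-dimethoxy-1-benzofuran-3-carbaldehyde | COc1cc2oc(-c3ccc(O)cc3O)c(C=O)c2c(OC)c1CCC(C)(C)O
F6 | step 7 | (2Z)-3-[2,4-bis(benzyloxy)phenyl]-2-[6-hydroxy-3-(3-hydroxy-3-methylbutyl)-2,4-dimethoxyphenyl]-N-methoxy-N-methylprop-2-enamide | CON(C)C(=O)/C(=C\c1ccc(OCc2ccccc2)cc1OCc1ccccc1)c1c(O)cc(OC)c(CCC(C)(C)O)c1OC
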